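**Retrosynthetic overview**

1. Feature (germacrane numbering): the enol-ether alkene C5=C6 joins the non-enolisable, ether-bearing C4 of the tetrahydrofuran (ring B, C1–O–C4) to the gamma carbon C6 of the butenolide (ring A). Cutting it by a retro vinylogous aldol/elimination opens the ten-membered carbocycle (ring C) to a C5 aldehyde tethered to a 2-silyloxyfuran.
2. End game after closure: C8 ester from (S)-2-methylglycidic acid (chloride then opens the epoxide at CH2), C13 acetate, C1 hemiketal from the methyl ketal.
3. Seco chain: C1–C2 by addition of a C2–C5 alkyllithium to a C1 Weinreb amide; the alkyllithium comes from (R)-linalool (source of C4) after two chemoselective ozonolyses. Acid methanolysis then forms ring B.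
4. Weinreb amide: C8–C9 by Negishi acylation of a furoyl chloride with the zinc homoenolate of methyl (S)-3-bromo-2-methylpropanoate (source of C10), C8 by CBS reduction. The furan comes from furan-3-ylmethanol with silicon placed on the future C12, so that singlet oxygen later gives the butenolide with the carbonyl next to C11 and no regiochemical ambiguity.
5. Ring order: furan (bought) → ring B (ketal, step 14) → ring A as butenolide and silyloxyfuran (steps 15, 17) → ring C (step 18).

Key step: step 18

Remark: germacrane numbering (C1–C15; C13 = oxygenated CH2 on C11, C14 = methyl on C10, C15 = methyl on C4) is used for all chain positions. FurSi = 5-(tert-butyldimethylsilyl)-4-{[(triisopropylsilyl)oxy]methyl}furan-3-yl; its silicon-bearing ring carbon is the future C12.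
Assumption: the two C1 anomers of the ring B methyl ketal interconvert in acidic methanol and the (1S)-anomer can be separated from the equilibrium mixture by chromatography.

**Route**

Step 1
Reactants: 1 furan-3-ylmethanol
Product: 2 tert-butyl(furan-3-ylmethoxy)dimethylsilane
Conditions: TBSCl, imidazole, DMF, 0 °C → rt
Reagents that add atoms: tert-butyldimethylsilyl chloride, CC(C)(C)[Si](C)(C)Cl
Why: Routine silylation of a primary alcohol places on oxygen the silicon that the next step moves onto the ring.

Step 2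
Reactants: 2 tert-butyl(furan-3-ylmethoxy)dimethylsilane
Product: 3 [2-(tert-butyldimethylsilyl)furan-3-yl]methanol
Conditions: nBuLi, HMPA, THF, −78 → 0 °C; H2O
Reagents that add atoms: none
Why: Lithiation at the furan alpha position next to the side chain is followed by a [1,4] O-to-C silyl shift (retro-Brook rearrangement) driven by alkoxide formation, a known entry to 2-silyl-3-(hydroxymethyl)furans that marks the future C12.

Step 3
Reactants: 3 [2-(tert-butyldimethylsilyl)furan-3-yl]methanol
Product: 7 5-(tert-butyldimethylsilyl)-4-{[(triisopropylsilyl)oxy]methyl}furan-3-carboxylic acid, via C4-lithio lithium alkoxide 4 (not isolated), via dilithium carboxylate 5 (not isolated), via silyl ester silyl ether 6 (not isolated)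
Conditions: nBuLi (2.2 equiv), DME, 0 °C; CO2, −78 °C; TIPSOTf (2.3 equiv), −78 → 0 °C; then K2CO3, MeOH/H2O, 0 °C; acidify to pH 4
Reagents that add atoms: carbon dioxide, O=C=O; triisopropylsilyl trifluoromethanesulfonate, CC(C)[Si](C(C)C)(C(C)C)OS(=O)(=O)C(F)(F)F
Why: With the neighbouring alpha position blocked by silicon, the lithium alkoxide directs the second lithiation to the adjacent beta position (known alkoxide-directed ortho-lithiation of 2-silyl-3-(hydroxymethyl)furans); carboxylation puts the future C8 there, silylation in the same flask avoids the free hydroxy acid (which could lactonise), and carbonate cleaves only the silyl ester.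

Step 4
Reactants: 7 5-(tert-butyldimethylsilyl)-4-{[(triisopropylsilyl)oxy]methyl}furan-3-carboxylic acid; 8 methyl (S)-3-bromo-2-methylpropanoate
Product: 11 methyl (2R)-4-(FurSi)-2-methyl-4-oxobutanoate (C8 ketone; C1 ester), via acid chloride 9 (not isolated), via zinc reagent 10 (not isolated)
Conditions: (a) 7, 1-chloro-N,N,2-trimethylprop-1-en-1-amine, CH2Cl2, 0 °C → rt; (b) 8, Zn dust, LiCl, THF, 40 °C; (c) Pd(PPh3)4 (5 mol%), THF, 0 °C → rt
Reagents that add atoms: none
Why: Negishi acylation under zerovalent palladium catalysis joins the acid chloride (made under neutral conditions) to the zinc homoenolate, whose C10 stereocentre is not the metal-bearing carbon and therefore comes through unchanged from 8.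

Step 5
Reactants: 11 methyl (2R)-4-(FurSi)-2-methyl-4-oxobutanoate
Product: 13 (3R,5S)-5-(FurSi)-3-methyloxolan-2-one (trans lactone), via hydroxy ester 12 (not isolated)
Conditions: (R)-2-methyl-CBS-oxazaborolidine [(R)-1-methyl-3,3-diphenyltetrahydro-1H,3H-pyrrolo[1,2-c][1,3,2]oxazaborole] (20 mol%), BH3·SMe2, THF, −30 °C; MeOH; then PPTS (cat.), toluene, 40 °C
Reagents that add atoms: none
Why: Corey–Bakshi–Shibata reduction of the furyl alkyl ketone with the (R)-catalyst should set C8 as S under catalyst control (furyl as the large group), and lactonisation gives the trans lactone, from which any cis lactone (C8 epimer) can be removed.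

Step 6
Reactants: 13 (3R,5S)-5-(FurSi)-3-methyloxolan-2-one
Product: 14 (2R,4S)-4-(FurSi)-4-hydroxy-N-methoxy-N,2-dimethylbutanamide
Conditions: MeNH(OMe)·HCl, iPrMgCl, THF, −20 → 0 °C
Reagents that add atoms: N,O-dimethylhydroxylamine hydrochloride, CNOC.Cl
Why: Aminolysis of the lactone by the chloromagnesium amide (Weinreb amide formation) opens the ring at low temperature without touching C10.

Step 7
Reactants: 14 (2R,4S)-4-(FurSi)-4-hydroxy-N-methoxy-N,2-dimethylbutanamide
Product: 15 (2R,4S)-4-[(tert-butyldimethylsilyl)oxy]-4-(FurSi)-N-methoxy-N,2-dimethylbutanamide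
Conditions: TBSOTf, 2,6-lutidine, CH2Cl2, −78 → 0 °C
Reagents that add atoms: tert-butyldimethylsilyl trifluoromethanesulfonate, CC(C)(C)[Si](C)(C)OS(=O)(=O)C(F)(F)F
Why: Silyl triflate silylation caps the hindered C8 hydroxyl before the hydroxy amide can relactonise.

Step 8
Reactants: 16 (R)-linalool
Product: 17 triethyl{[(3R)-3,7-dimethylocta-1,6-dien-3-yl]oxy}silane
Conditions: TESOTf, 2,6-lutidine, CH2Cl2, −78 → 0 °C
Reagents that add atoms: triethylsilyl trifluoromethanesulfonate, CC[Si](CC)(CC)OS(=O)(=O)C(F)(F)F
Why: Low-temperature silylation of the tertiary allylic alcohol masks the C4 oxygen for the organolithium chemistry without ionising it.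

Step 9
Reactants: 17 triethyl{[(3R)-3,7-dimethylocta-1,6-dien-3-yl]oxy}silane
Product: 18 (4R)-4-methyl-4-[(triethylsilyl)oxy]hex-5-enal
Conditions: O3, CH2Cl2, −78 °C (Sudan Red 7B end point); PPh3, −78 °C → rt
Reagents that add atoms: ozone, [O-][O+]=O
Why: Chemoselective ozonolysis: electrophilic ozone takes the trisubstituted alkene far faster than the vinyl group on the quaternary, silyloxy-bearing carbon, and the dye end point stops the reaction there.

Step 10
Reactants: 18 (4R)-4-methyl-4-[(triethylsilyl)oxy]hex-5-enal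
Product: 19 tert-butyldimethyl{[(4R)-4-methyl-4-(triethylsilyloxy)hexa-1,5-dien-1-yl]oxy}silane (E/Z mixture)
Conditions: TBSOTf, Et3N, CH2Cl2, 0 °C → rt
Reagents that add atoms: tert-butyldimethylsilyl trifluoromethanesulfonate, CC(C)(C)[Si](C)(C)OS(=O)(=O)C(F)(F)F
Why: Soft enolisation of the aldehyde gives the enol silyl ether (either geometry serves), which prepares the excision of the aldehyde carbon.

Step 11
Reactants: 19 tert-butyldimethyl{[(4R)-4-methyl-4-(triethylsilyloxy)hexa-1,5-dien-1-yl]oxy}silane
Product: 20 (3R)-3-methyl-3-[(triethylsilyl)oxy]pent-4-en-1-ol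
Conditions: O3 (1 equiv), CH2Cl2/MeOH, −78 °C; NaBH4, −78 → 0 °C
Reagents that add atoms: ozone, [O-][O+]=O
Why: The electron-rich enol ether is ozonised much faster than the vinyl group (chemoselective ozonolysis), removing one carbon, and borohydride reduces the beta-silyloxy aldehyde in the flask before it can eliminate.

Step 12
Reactants: 20 (3R)-3-methyl-3-[(triethylsilyl)oxy]pent-4-en-1-ol
Product: 21 triethyl{[(3R)-5-iodo-3-methylpent-1-en-3-yl]oxy}silane
Conditions: I2, PPh3, imidazole, CH2Cl2, 0 °C
Reagents that add atoms: iodine, [I][I]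
Why: Appel-type iodination converts the primary alcohol under buffered conditions that leave the tertiary silyl ether alone.

Step 13
Reactants: 21 triethyl{[(3R)-5-iodo-3-methylpent-1-en-3-yl]oxy}silane; 15 (2R,4S)-4-[(tert-butyldimethylsilyl)oxy]-4-(FurSi)-N-methoxy-N,2-dimethylbutanamide
Product: 23 (4R,8S,10R) seco ketone: CH2=CH–C4(CH3)(OTES)–C3H2–C2H2–C1(=O)–C10H(CH3)–C9H2–C8H(OTBS)–FurSi, via alkyllithium 22 (not isolated)
Conditions: 21 (1.3 equiv), tBuLi (2.6 equiv), Et2O/pentane, −78 °C; then 15, Et2O, −78 °C
Reagents that add atoms: none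
Why: Iodine–lithium exchange gives a primary alkyllithium (a 4-pentenyllithium, which does not cyclise, with a hindered tertiary silyl ether that does not migrate at −78 °C) that adds once to the Weinreb amide through its stable chelate, forming C1–C2 without epimerising C10.

Step 14
Reactants: 23 (4R,8S,10R) seco ketone
Product: 26 (1S,4R,8S,10R) ring B methyl ketal: 2-methoxy-5-methyl-5-vinyltetrahydrofuran whose C1 carries the C10H(CH3)–C9H2–C8H(OTBS)–FurSi chain cis to the vinyl group, via hydroxy ketone 24 (not isolated), via C1-epimeric ketal 25 (not isolated)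
Conditions: camphorsulfonic acid (10 mol%), MeOH/CH2Cl2, 0 °C → rt; Et3N; chromatography; mixed fractions returned unpurified to the same acid
Reagents that add atoms: methanol, CO
Why: Acid methanolysis removes the tertiary triethylsilyl ether much faster than the primary TIPS or the hindered secondary TBS ether, and the freed C4 hydroxyl closes on the C1 ketone (ketalisation) to give the (1R)-anomer 25 and the (1S)-anomer 26, which interconvert through the ring B oxocarbenium ion under the acid, so that C1 is under thermodynamic control; 26 is separated after the amine quench and the fractions that still hold 25 go back into the same acid, where 25 should re-enter the equilibrium and be drawn on to 26.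

Step 15
Reactants: 26 (1S,4R,8S,10R) ring B methyl ketal
Product: 28 (1S,4R,8S,10R) butenolide: C7=C11 lactone with C12 carbonyl; C6H2; C13 OTIPS; C8 OTBS; vinyl on C4, via C6-hydroxybutenolide 27 (not isolated)
Conditions: O2, hν (visible), 5,10,15,20-tetraphenylporphyrin (cat.), CH2Cl2, −78 °C; then MeOH, NaBH4, −40 → 0 °C; pH 5 buffer
Reagents that add atoms: oxygen (sensitised to singlet oxygen), O=O
Why: Singlet oxygen adds across the furan and the silyl group migrates to the peroxide, so the silicon-bearing carbon becomes C12 (known regiospecific photooxygenation of 2-silylfurans to gamma-hydroxybutenolides); borohydride reduction of the masked C6 aldehyde and spontaneous lactonisation give the butenolide, while the vinyl group, having no allylic hydrogen, is inert.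

Step 16
Reactants: 28 (1S,4R,8S,10R) butenolide
Product: 29 (1S,4R,8S,10R) C5 aldehyde butenolide
Conditions: OsO4 (2 mol%), NaIO4, 2,6-lutidine, dioxane/H2O, rt
Reagents that add atoms: osmium tetroxide (catalytic oxygen carrier), O=[Os](=O)(=O)=O; sodium periodate (terminal oxidant), [Na+].[O-]I(=O)(=O)=O
Why: Johnson–Lemieux cleavage: OsO4 prefers the unhindered monosubstituted alkene to the tetrasubstituted, electron-poor butenolide alkene, and periodate cleaves the diol to the non-enolisable aldehyde under lutidine buffering that protects the ketal.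

Step 17
Reactants: 29 (1S,4R,8S,10R) C5 aldehyde butenolide
Product: 30 (1S,4R,8S,10R) seco C5 aldehyde 2-(triisopropylsilyloxy)furan: C12 OTIPS; C13 OTIPS; C8 OTBS; C1 methyl ketal
Conditions: TIPSOTf (1.1 equiv), Et3N (3 equiv), CH2Cl2, −78 → 0 °C; filtration through Et3N-deactivated silica, used at once
Reagents that add atoms: triisopropylsilyl trifluoromethanesulfonate, CC(C)[Si](C(C)C)(C(C)C)OS(=O)(=O)C(F)(F)F
Why: O-silylation of the lactone carbonyl with gamma-deprotonation by the amine is the standard preparation of 2-silyloxyfurans; the aldehyde has no alpha hydrogen, and excess amine with barely one equivalent of the bulky triflate at low temperature should hold back Lewis-acid-promoted aldol closure and ketal ionisation.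

Step 18
Reactants: 30 (1S,4R,8S,10R) seco C5 aldehyde 2-(triisopropylsilyloxy)furan
Product: 34 (1S,4R,8S,10R; 5E) bridged dienolide: ring C closed through C5=C6; C1 methyl ketal; C8 OTBS; C13 OTIPS, via tetrabutylammonium furanolate 31 (not isolated), via C5 aldol 32 (not isolated), via C5 acetate 33 (not isolated)
Conditions: [Bu4N][Ph3SiF2] (1.1 equiv), THF, 0.002 M, −20 °C, slow addition of 30; then Ac2O, DBU, 0 °C → rt
Reagents that add atoms: none
Why: Proposed new method: fluoride from the silicate cleaves the O–Si bond of the silyloxyfuran to give the 2-oxidofuran 31, which can form a productive bond to the tethered C5 aldehyde only at C6 because C11 is tetrasubstituted; the aldolate 32 is acetylated to 33, and DBU removes the acidic C6–H so that acetate leaves by E1cB to give the C5=C6 alkene. The closest known chemistry is the intermolecular one-pot vinylogous Mukaiyama aldol/elimination of 2-silyloxyfurans with aldehydes to gamma-alkylidene butenolides; its use to close a medium ring is new. Ring C forms by 10-exo-trig attack on the aldehyde carbonyl (9-exo-trig if the path through the ether oxygen is counted), with the cis-2,5 arrangement of the two arms on the tetrahydrofuran and the flat furan preorganising the chain ends. No new stereocentre survives: C5 and C6 are stereogenic only in 32 and 33, and the alkene geometry with C4 cis to C7 is the only one the bridge allows. The step needs reaction at C6 and not at C11 or oxygen, ring closure and not dimerisation, and forward drive against retro-aldol; these rest on the substituted C11, on high dilution with slow addition, and on the elimination to the conjugated dienolide being the only irreversible event (acetyl transfer from any O-acetylated furanolate is reversible under the conditions). The aldehyde is non-enolisable and alpha-oxygenated, hence reactive, and the methyl ketal keeps C1 from competing as an electrophile for C6 (which would close a six-membered ring).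

Step 19
Reactants: 34 (1S,4R,8S,10R; 5E) bridged dienolide
Product: 35 (1S,4R,8S,10R; 5E) C8,C13-diol C1 methyl ketal
Conditions: TBAF, AcOH (1:1), THF, 0 °C → rt
Reagents that add atoms: none
Why: Acetic-acid-buffered fluoride desilylation removes both silyl ethers without the basicity that would endanger the dienolide and without acid strong enough to disturb the methyl ketal.

Step 20
Reactants: 35 (1S,4R,8S,10R; 5E) C8,C13-diol C1 methyl ketal
Product: 36 (1S,4R,8S,10R; 5E) 13-O-acetate with free C8 hydroxyl
Conditions: Ac2O (1.1 equiv), 2,4,6-collidine, CH2Cl2, −20 → 0 °C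
Reagents that add atoms: acetic anhydride, CC(=O)OC(C)=O
Why: Selective acylation: the primary allylic C13 hydroxyl reacts much faster than the hindered secondary C8 hydroxyl next to the tetrasubstituted alkene.

Step 21
Reactants: 37 methyl (S)-2-methylglycidate
Product: 38 (S)-2-methyloxirane-2-carboxylic acid
Conditions: KOH, MeOH/H2O, 0 °C; KHSO4 (aq), 0 °C, extraction, used at once
Reagents that add atoms: potassium hydroxide, [K+].[OH-]
Why: Cold saponification and careful acidification give the alpha-methyl glycidic acid without touching its quaternary stereocentre.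

Step 22
Reactants: 36 (1S,4R,8S,10R; 5E) 13-O-acetate with free C8 hydroxyl; 38 (S)-2-methyloxirane-2-carboxylic acid
Product: 40 (1S,4R,8S,10R; 5E) C8 (2S)-2-methyloxirane-2-carboxylate 13-O-acetate C1 methyl ketal, via mixed anhydride 39 (not isolated)
Conditions: 38, 2,4,6-trichlorobenzoyl chloride, Et3N, THF, rt; then 36, DMAP, toluene, rt
Reagents that add atoms: none
Why: Yamaguchi esterification: DMAP attacks the less hindered glycidyl carbonyl of the mixed anhydride and the acylpyridinium acylates the hindered C8 hydroxyl with retention at C8, while the epoxide survives the non-nucleophilic medium.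

Step 23
Reactants: 40 (1S,4R,8S,10R; 5E) C8 (2S)-2-methyloxirane-2-carboxylate 13-O-acetate C1 methyl ketal
Product: 42 CNP0414417.3 (target), via chlorohydrin methyl ketal 41 (not isolated)
Conditions: LiCl, AcOH, THF, rt; then H2O, 35 °C
Reagents that add atoms: lithium chloride, [Li+].[Cl-]; water, O
Why: Acid-assisted SN2 opening of the epoxide by chloride (halohydrin formation) occurs at the unhindered CH2 and leaves the side-chain stereocentre untouched (now R by priority change), and the added water hydrolyses the methyl ketal to the hemiketal, whose C1 configuration is fixed by the bridge.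

**Compound list**

1 | furan-3-ylmethanol | OCc1ccoc1 | starting material
2 | tert-butyl(furan-3-ylmethoxy)dimethylsilane | CC(C)(C)[Si](C)(C)OCc1ccoc1 | intermediate
3 | [2-(tert-butyldimethylsilyl)furan-3-yl]methanol | OCc1ccoc1[Si](C)(C)C(C)(C)C | intermediate
4 | lithium [2-(tert-butyldimethylsilyl)-4-lithiofuran-3-yl]methoxide | [Li]OCc1c([Li])coc1[Si](C)(C)C(C)(C)C | intermediate
5 | dilithium 5-(tert-butyldimethylsilyl)-4-(oxidomethyl)furan-3-carboxylate | [Li]OCc1c(C(=O)O[Li])coc1[Si](C)(C)C(C)(C)C | intermediate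
6 | triisopropylsilyl 5-(tert-butyldimethylsilyl)-4-{[(triisopropylsilyl)oxy]methyl}furan-3-carboxylate | CC(C)[Si](C(C)C)(C(C)C)OCc1c(C(=O)O[Si](C(C)C)(C(C)C)C(C)C)coc1[Si](C)(C)C(C)(C)C | intermediate
7 | 5-(tert-butyldimethylsilyl)-4-{[(triisopropylsilyl)oxy]methyl}furan-3-carboxylic acid | CC(C)[Si](C(C)C)(C(C)C)OCc1c(C(=O)O)coc1[Si](C)(C)C(C)(C)C | intermediate
8 | methyl (S)-3-bromo-2-methylpropanoate | COC(=O)[C@H](C)CBr | starting material
9 | 5-(tert-butyldimethylsilyl)-4-{[(triisopropylsilyl)oxy]methyl}furan-3-carbonyl chloride | CC(C)[Si](C(C)C)(C(C)C)OCc1c(C(Cl)=O)coc1[Si](C)(C)C(C)(C)C | intermediate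
10 | (S)-(3-methoxy-2-methyl-3-oxopropyl)zinc bromide | COC(=O)[C@H](C)C[Zn]Br | intermediate
11 | methyl (2R)-4-(FurSi)-2-methyl-4-oxobutanoate | COC(=O)[C@H](C)CC(=O)c1coc([Si](C)(C)C(C)(C)C)c1CO[Si](C(C)C)(C(C)C)C(C)C | intermediate
12 | methyl (2R,4S)-4-(FurSi)-4-hydroxy-2-methylbutanoate | COC(=O)[C@H](C)C[C@H](O)c1coc([Si](C)(C)C(C)(C)C)c1CO[Si](C(C)C)(C(C)C)C(C)C | intermediate
13 | (3R,5S)-5-(FurSi)-3-methyloxolan-2-one (trans) | C[C@@H]1C[C@H](OC1=O)c2coc([Si](C)(C)C(C)(C)C)c2CO[Si](C(C)C)(C(C)C)C(C)C | intermediate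
14 | (2R,4S)-4-(FurSi)-4-hydroxy-N-methoxy-N,2-dimethylbutanamide | CON(C)C(=O)[C@H](C)C[C@H](O)c1coc([Si](C)(C)C(C)(C)C)c1CO[Si](C(C)C)(C(C)C)C(C)C | intermediate
15 | (2R,4S)-4-[(tert-butyldimethylsilyl)oxy]-4-(FurSi)-N-methoxy-N,2-dimethylbutanamide | CON(C)C(=O)[C@H](C)C[C@H](O[Si](C)(C)C(C)(C)C)c1coc([Si](C)(C)C(C)(C)C)c1CO[Si](C(C)C)(C(C)C)C(C)C | intermediate
16 | (R)-linalool | CC(C)=CCC[C@@](C)(O)C=C | starting material
17 | triethyl{[(3R)-3,7-dimethylocta-1,6-dien-3-yl]oxy}silane | CC(C)=CCC[C@@](C)(O[Si](CC)(CC)CC)C=C | intermediate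
18 | (4R)-4-methyl-4-[(triethylsilyl)oxy]hex-5-enal | O=CCC[C@@](C)(O[Si](CC)(CC)CC)C=C | intermediate
19 | tert-butyldimethyl{[(4R)-4-methyl-4-(triethylsilyloxy)hexa-1,5-dien-1-yl]oxy}silane (E/Z) | CC(C)(C)[Si](C)(C)OC=CC[C@@](C)(O[Si](CC)(CC)CC)C=C | intermediate
20 | (3R)-3-methyl-3-[(triethylsilyl)oxy]pent-4-en-1-ol | OCC[C@@](C)(O[Si](CC)(CC)CC)C=C | intermediate
21 | triethyl{[(3R)-5-iodo-3-methylpent-1-en-3-yl]oxy}silane | ICC[C@@](C)(O[Si](CC)(CC)CC)C=C | intermediate
22 | [(3R)-3-methyl-3-(triethylsilyloxy)pent-4-en-1-yl]lithium | [Li]CC[C@@](C)(O[Si](CC)(CC)CC)C=C | intermediate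
23 | (4R,8S,10R) seco ketone (C4 OTES; C8 OTBS; C1 ketone; FurSi on C8) | C=C[C@](C)(O[Si](CC)(CC)CC)CCC(=O)[C@H](C)C[C@H](O[Si](C)(C)C(C)(C)C)c1coc([Si](C)(C)C(C)(C)C)c1CO[Si](C(C)C)(C(C)C)C(C)C | intermediate
24 | (4R,8S,10R) C4-hydroxy C1-ketone | C=C[C@](C)(O)CCC(=O)[C@H](C)C[C@H](O[Si](C)(C)C(C)(C)C)c1coc([Si](C)(C)C(C)(C)C)c1CO[Si](C(C)C)(C(C)C)C(C)C | intermediate
25 | (1R,4R,8S,10R) ring B methyl ketal, C10 chain trans to vinyl (equilibrates to 26 under the acid) | C=C[C@@]1(C)CC[C@@](OC)(O1)[C@H](C)C[C@H](O[Si](C)(C)C(C)(C)C)c2coc([Si](C)(C)C(C)(C)C)c2CO[Si](C(C)C)(C(C)C)C(C)C | intermediate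
26 | (1S,4R,8S,10R) ring B methyl ketal, C10 chain cis to vinyl | C=C[C@@]1(C)CC[C@](OC)(O1)[C@H](C)C[C@H](O[Si](C)(C)C(C)(C)C)c2coc([Si](C)(C)C(C)(C)C)c2CO[Si](C(C)C)(C(C)C)C(C)C | intermediate
27 | (1S,4R,8S,10R) C6-hydroxybutenolide (C6 epimers) | C=C[C@@]1(C)CC[C@](OC)(O1)[C@H](C)C[C@H](O[Si](C)(C)C(C)(C)C)C2=C(CO[Si](C(C)C)(C(C)C)C(C)C)C(=O)OC2O | intermediate
28 | (1S,4R,8S,10R) butenolide with vinyl on C4 | C=C[C@@]1(C)CC[C@](OC)(O1)[C@H](C)C[C@H](O[Si](C)(C)C(C)(C)C)C2=C(CO[Si](C(C)C)(C(C)C)C(C)C)C(=O)OC2 | intermediate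
29 | (1S,4R,8S,10R) C5 aldehyde butenolide | O=C[C@@]1(C)CC[C@](OC)(O1)[C@H](C)C[C@H](O[Si](C)(C)C(C)(C)C)C2=C(CO[Si](C(C)C)(C(C)C)C(C)C)C(=O)OC2 | intermediate
30 | (1S,4R,8S,10R) seco C5 aldehyde 2-(triisopropylsilyloxy)furan (key-step precursor) | O=C[C@@]1(C)CC[C@](OC)(O1)[C@H](C)C[C@H](O[Si](C)(C)C(C)(C)C)c2coc(O[Si](C(C)C)(C(C)C)C(C)C)c2CO[Si](C(C)C)(C(C)C)C(C)C | intermediate
31 | tetrabutylammonium furanolate of 30 | O=C[C@@]1(C)CC[C@](OC)(O1)[C@H](C)C[C@H](O[Si](C)(C)C(C)(C)C)c2coc([O-])c2CO[Si](C(C)C)(C(C)C)C(C)C.CCCC[N+](CCCC)(CCCC)CCCC | intermediate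
32 | cyclised C5 aldol (C5 and C6 epimers; formed as the alkoxide) | CC(C)[Si](C(C)C)(C(C)C)OCC1=C2C(C(O)[C@@]3(C)CC[C@](OC)(O3)[C@H](C)C[C@@H]2O[Si](C)(C)C(C)(C)C)OC1=O | intermediate
33 | cyclised C5 acetate (C5 and C6 epimers) | CC(C)[Si](C(C)C)(C(C)C)OCC1=C2C(C(OC(C)=O)[C@@]3(C)CC[C@](OC)(O3)[C@H](C)C[C@@H]2O[Si](C)(C)C(C)(C)C)OC1=O | intermediate
34 | (1S,4R,8S,10R; 5E) bridged dienolide, C1 methyl ketal, C8 OTBS, C13 OTIPS (key-step product) | CC(C)[Si](C(C)C)(C(C)C)OCC1=C2/C(=C\[C@@]3(C)CC[C@](OC)(O3)[C@H](C)C[C@@H]2O[Si](C)(C)C(C)(C)C)OC1=O | intermediate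
35 | (1S,4R,8S,10R; 5E) C8,C13-diol C1 methyl ketal | OCC1=C2/C(=C\[C@@]3(C)CC[C@](OC)(O3)[C@H](C)C[C@@H]2O)OC1=O | intermediate
36 | (1S,4R,8S,10R; 5E) 13-O-acetate, free C8 hydroxyl | CC(=O)OCC1=C2/C(=C\[C@@]3(C)CC[C@](OC)(O3)[C@H](C)C[C@@H]2O)OC1=O | intermediate
37 | methyl (S)-2-methylglycidate | COC(=O)[C@@]1(C)OC1 | starting material
38 | (S)-2-methyloxirane-2-carboxylic acid | OC(=O)[C@@]1(C)OC1 | intermediate
39 | (S)-2-methyloxirane-2-carboxylic 2,4,6-trichlorobenzoic anhydride | O=C(OC(=O)c1c(Cl)cc(Cl)cc1Cl)[C@@]2(C)OC2 | intermediate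
40 | (1S,4R,8S,10R; 5E) C8 (2S)-2-methyloxirane-2-carboxylate, 13-O-acetate, C1 methyl ketal | CC(=O)OCC1=C2/C(=C\[C@@]3(C)CC[C@](OC)(O3)[C@H](C)C[C@@H]2OC(=O)[C@@]4(C)OC4)OC1=O | intermediate
41 | (1S,4R,8S,10R; 5E) C8 (2R)-3-chloro-2-hydroxy-2-methylpropanoate, 13-O-acetate, C1 methyl ketal | CC(=O)OCC1=C2/C(=C\[C@@]3(C)CC[C@](OC)(O3)[C@H](C)C[C@@H]2OC(=O)[C@@](C)(O)CCl)OC1=O | intermediate
42 | CNP0414417.3: (1S,4R,8S,10R; 5E) C1 hemiketal, C8 (2R)-3-chloro-2-hydroxy-2-methylpropanoate, 13-O-acetate | CC(=O)OCC1=C2/C(=C\[C@@]3(C)CC[C@](O)(O3)[C@H](C)C[C@@H]2OC(=O)[C@@](C)(O)CCl)OC1=O | target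

**Totals and risks**

Total step count: 23. Longest linear sequence: 17 steps (steps 1–7, 13–20, 22, 23).

Steps most likely to fail:

1. Step 18 (the proposed new method). Ring closure may lose to intermolecular aldol addition, the strained aldolate may revert by retro-aldol before it is acetylated, or the anhydride may consume the furanolate at oxygen. The fallback uses known chemistry and replaces aldol addition/elimination by olefination at the same bond. It sets out from hydroxybutenolide 27, obtained by stopping step 15 before the borohydride. Dimethyl phosphite with a catalytic amine base (Pudovik addition to the ring-opened aldehyde, then relactonisation, as is standard for such pseudo-acids) should give the C6 dimethyl phosphonate butenolide F1. Johnson–Lemieux cleavage as in step 16 gives the phosphonate C5 aldehyde F2. LiCl and DBU in MeCN at high dilution (Masamune–Roush conditions) then close ring C by intramolecular Horner–Wadsworth–Emmons olefination, and the route is rejoined at 34.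

2. Step 17. The silyl triflate may trigger aldol closure or ionise the methyl ketal before the silyloxyfuran is secured, and the silyloxyfuran may hydrolyse during isolation. The fallback gives up isolation and fluoride activation and sets out from aldehyde butenolide 29. TBSOTf and iPr2NEt in CH2Cl2 at high dilution form the tert-butyldimethylsilyloxyfuran aldehyde F3 in the flask; silyl-triflate-promoted vinylogous Mukaiyama closure gives the cyclised C5 silyl ether F4; DBU added to the same flask eliminates silanol, and the route is rejoined at 34.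

3. Step 15. With the bulky tert-butyldimethylsilyl group the silyl shift in the endoperoxide may be slow, so that the endoperoxide breaks down without regiocontrol or takes up methanol, and borohydride may reduce the butenolide further. The fallback sets out from ketal 26 and uses peracid instead of singlet oxygen: buffered peracetic acid (NaOAc, CH2Cl2, 0 °C) epoxidises the silicon-bearing double bond and a 1,2-silyl shift with loss of silicon makes that carbon the lactone carbonyl (a known direct conversion of 2-silylfurans into butenolides). This should give the deconjugated C6=C7 lactone F5, which Et3N isomerises into conjugation, and the route is rejoined at 28.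

Further compounds
F1 | step 18 | (1S,4R,8S,10R) butenolide with dimethoxyphosphoryl on C6 and vinyl on C4 (C6 epimers) | C=C[C@@]1(C)CC[C@](OC)(O1)[C@H](C)C[C@H](O[Si](C)(C)C(C)(C)C)C2=C(CO[Si](C(C)C)(C(C)C)C(C)C)C(=O)OC2P(=O)(OC)OC
F2 | step 18 | (1S,4R,8S,10R) C5 aldehyde butenolide with dimethoxyphosphoryl on C6 | O=C[C@@]1(C)CC[C@](OC)(O1)[C@H](C)C[C@H](O[Si](C)(C)C(C)(C)C)C2=C(CO[Si](C(C)C)(C(C)C)C(C)C)C(=O)OC2P(=O)(OC)OC
F3 | step 17 | (1S,4R,8S,10R) seco C5 aldehyde 2-(tert-butyldimethylsilyloxy)furan | O=C[C@@]1(C)CC[C@](OC)(O1)[C@H](C)C[C@H](O[Si](C)(C)C(C)(C)C)c2coc(O[Si](C)(C)C(C)(C)C)c2CO[Si](C(C)C)(C(C)C)C(C)C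
F4 | step 17 | cyclised C5 tert-butyldimethylsilyl ether (C5 and C6 epimers) | CC(C)[Si](C(C)C)(C(C)C)OCC1=C2C(C(O[Si](C)(C)C(C)(C)C)[C@@]3(C)CC[C@](OC)(O3)[C@H](C)C[C@@H]2O[Si](C)(C)C(C)(C)C)OC1=O
F5 | step 15 | (1S,4R,8S,10R) deconjugated lactone (C6=C7; C11–H) with vinyl on C4 | C=C[C@@]1(C)CC[C@](OC)(O1)[C@H](C)C[C@H](O[Si](C)(C)C(C)(C)C)C2=COC(=O)C2CO[Si](C(C)C)(C(C)C)C(C)C
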